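**Overview**
1. Cuts: C13=C14 (olefination), then C9–C11 (addition to a C9 ketone), then C1–C10 and C4–C5 together in a retro-[4+2] that lifts ring A off ring B.
2. Enabling feature: H-5 and the C10 methyl are cis (cis A/B fusion). Ring B (C5–C10) has methyls on C8 and C10, oxygen on C6, and the chain on C9 para to C6. This is the 2,6-dimethyl-1,4-benzoquinone pattern, and C1–C4 with C18/C19 is 4-methylpenta-1,3-diene.
3. Forward order: ring B is bought, ring A closes in step 1, C11–C13/C16 joins C9 in step 4, and C14–C15 joins C13 in step 14.
4. Stereochemistry: C5/C10 come from suprafacial addition under a chiral cationic boron Lewis acid. A temporary 6β-OH (convex-face hydride) places the epoxide β and thereby fixes C8.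
5. The 8β-OH then steers H2 to C9 and, after oxidation at C6, steers hydride to C6 (6α-carbinol, acetylated). The olefination gives the E alkene.

Key step: step 1

Convention: labdane numbering is used. α is the face of ring B that carries H-5 and the C10 methyl; β is the face that carries C1 and C4.
Assumption 1: the (S)-oxazaborolidine is assigned from the accepted binding model (boron on the carbonyl lone pair syn to the α-C–H, that hydrogen in contact with the ring oxygen, one phenyl group under the reacting C=C). The (R)-antipode is equally available if the sense proves opposite.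
Assumption 2: the exocyclic C9=C11 bond made in step 5 is drawn with C12 syn to C8. The geometry has no consequence because C11 becomes CH2 in step 9.

**Step 1**
Reactants: 1 2,6-dimethyl-1,4-benzoquinone; 2 4-methylpenta-1,3-diene
Product: 3 cis-fused ene-dione (4aS,8aR)-2,5,5,8a-tetramethyl-4a,5,8,8a-tetrahydronaphthalene-1,4-dione (ketones at C6 and C9, C7=C8, C2=C3, H-5 and C10 methyl both α)
Conditions: (S)-3,3-diphenyl-1-(2-methylphenyl)tetrahydro-1H,3H-pyrrolo[1,2-c][1,3,2]oxazaborole (20 mol %), HN(SO2CF3)2 (18 mol %), 2 (5 equiv), CH2Cl2, −78 to −20 °C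
Reagents that add atoms: none
Why: The protonated oxazaborolidine binds 1 at the C6 carbonyl, the only one with C–H groups on both sides and the more basic one because both ring methyls donate to it vinylogously, so the methyl-bearing β-carbon C10 becomes the most electrophilic position and the unsubstituted CH2 terminus of 2 (largest HOMO coefficient, future C1) bonds there slightly ahead of the CMe2 terminus (future C4) at C5 in a concerted but asynchronous [4+2] cycloaddition. The closest known reaction type is the enantioselective Diels–Alder reaction of 2,6-dialkyl-1,4-benzoquinones with acyclic dienes under cationic oxazaborolidine catalysis, and the same orientation is known for Lewis-acid-catalysed additions of 1-substituted dienes to this quinone. Ring A (C1–C5, C10) closes as a six-membered ring by suprafacial–suprafacial cycloaddition across C5=C10, both new σ bonds (C1–C10, C4–C5) being made in the one step. C5 and C10 are created together: their cis relation follows from suprafacial addition to the ring alkene and their absolute configuration from the catalyst, whose α-C–H···O contact holds the quinone over one phenyl group so that only the open face can be reached, and since neither diene terminus becomes stereogenic, endo and exo approaches converge on 3. The step needs regio-, face and mono-addition selectivity: the regiochemistry is reinforced sterically because the alternative would join two fully substituted carbons, the two C=C bonds of 1 are symmetry-equivalent, 3 is a much poorer dienophile than 1, and the angular methyl prevents aromatisation. The Z-methyl of 2 disfavours the s-cis conformer, which is why an excess of diene and the strongly activated cationic complex are used.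

**Step 2**
Reactants: 3 cis-fused ene-dione
Product: 4 6β-hydroxy enone (6β-OH, C7=C8, C9 ketone, C2=C3)
Conditions: NaBH4, CeCl3·7H2O, MeOH/CH2Cl2, −78 °C
Reagents that add atoms: none
Why: Luche 1,2-reduction: the C6 carbonyl sits between two C–H carbons whereas C9 is wedged between quaternary C10 and the C8 methyl, so C6 reacts first, and hydride enters from the convex α face of the folded cis-bicycle to set the temporary 6β-carbinol, which also takes away the acidity of H-5.

**Step 3**
Reactants: 4 6β-hydroxy enone
Product: 5 6β-triethylsilyloxy enone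
Conditions: Et3SiCl, imidazole, CH2Cl2, 0 °C to rt
Reagents that add atoms: chlorotriethylsilane, CC[Si](Cl)(CC)CC
Why: Routine silylation of a secondary allylic alcohol with a chlorosilane and imidazole; the triethylsilyl ether removes the acidic proton before the organometallic step, keeps the Burgess reagent away from C6 and falls to fluoride without harm to the ketal.

**Step 4**
Reactants: 5 6β-triethylsilyloxy enone; 6 2-(2-bromoethyl)-2-methyl-1,3-dioxolane
Product: 9 C9 tertiary allylic alcohol (9β-OH; 9α-CH2CH2C(CH3)(OCH2CH2O); 6β-OSiEt3; C7=C8), via Grignard reagent 7 (not isolated), via organocerium reagent 8 (not isolated)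
Conditions: 6, Mg, THF, 20–25 °C; anhydrous CeCl3, THF, −78 °C; then 5, −78 to 0 °C; aq NH4Cl
Reagents that add atoms: none
Why: Organocerium 1,2-addition: the weakly basic, strongly oxophilic cerium reagent adds to the crowded α-methyl enone carbonyl where a Grignard reagent alone would tend to reduce or add in conjugate fashion, attack is expected from the α face because C1 stands axial over the β face, and the resulting C9 configuration is of no consequence since step 5 erases it.

**Step 5**
Reactants: 9 C9 tertiary allylic alcohol
Product: 11 6β-triethylsilyloxy 2,7,9(11)-triene (exocyclic C9=C11), via sulfamate ester 10 (not isolated)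
Conditions: Burgess reagent (MeO2C–N(−)–SO2–N(+)Et3), toluene, rt to 70 °C
Reagents that add atoms: none
Why: Burgess dehydration, a syn elimination through the sulfamate ester: C8 is sp2 and C10 is quaternary, so only C11 offers a β-hydrogen and the exocyclic C9=C11 bond, conjugated with C7=C8, is the sole possible alkene, formed under neutral conditions that spare silyl ether and ketal.

**Step 6**
Reactants: 11 6β-triethylsilyloxy 2,7,9(11)-triene
Product: 12 6β-hydroxy 2,7,9(11)-triene
Conditions: Bu4NF, THF, 0 °C
Reagents that add atoms: none
Why: Fluoride-induced desilylation driven by the strong Si–F bond; diene, ketal and C2=C3 are inert to Bu4NF at 0 °C and no stereocentre is touched.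

**Step 7**
Reactants: 12 6β-hydroxy 2,7,9(11)-triene
Product: 13 7β,8β-epoxy 6β-alcohol (C9=C11 and C2=C3 retained)
Conditions: VO(acac)2 (5 mol %), t-BuOOH (decane), CH2Cl2, 0 °C
Reagents that add atoms: tert-butyl hydroperoxide, CC(C)(C)OO
Why: Vanadium-catalysed hydroxyl-directed epoxidation: the vanadate ester of the pseudo-axial 6β-hydroxyl hands the peroxide oxygen to the same (β) face of the adjoining C7=C8 bond, which overrides the intrinsic convex-face bias and sets C7 and C8, while C9=C11 and C2=C3 lack an allylic hydroxyl and react far more slowly.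

**Step 8**
Reactants: 13 7β,8β-epoxy 6β-alcohol
Product: 14 6β,8β-diol (8α-methyl) with exocyclic C9=C11 and C2=C3
Conditions: LiAlH4, THF, 0 °C to rt; then H2O
Reagents that add atoms: none
Why: SN2 opening of an epoxide by hydride: attack at the secondary C7 from the open α face, anti to the C7–O bond, is both the less hindered and the trans-diaxial (Fürst–Plattner) mode, the C8–O bond is never broken so the 8β-hydroxyl/8α-methyl arrangement is kept, and a cis-epoxy alkoxide cannot undergo Payne rearrangement.

**Step 9**
Reactants: 14 6β,8β-diol with exocyclic C9=C11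
Product: 15 saturated 6β,8β-diol (H-9β, chain 9α, ring A saturated)
Conditions: [Ir(cod)(PCy3)(py)]PF6 (10 mol %), H2, CH2Cl2, rt
Reagents that add atoms: none
Why: Hydroxyl-directed homogeneous hydrogenation: the cationic iridium centre binds the axial allylic 8β-hydroxyl (the 6β-hydroxyl lies on the same face) and transfers H2 to the β face of C9=C11, which sets H-9β and pushes the chain α, against the outcome expected from an undirected catalyst, and the unhindered C2=C3 bond is saturated in the same operation.

**Step 10**
Reactants: 15 saturated 6β,8β-diol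
Product: 16 8β-hydroxy 6-ketone
Conditions: Dess–Martin periodinane, NaHCO3, CH2Cl2, 0 °C; used crude
Reagents that add atoms: none
Why: Dess–Martin oxidation: only the secondary 6β-carbinol can be oxidised, and the bicarbonate buffer, the low temperature and direct use of the crude ketone guard against enolisation at C5 (loss of the cis fusion) and against β-elimination of the 8-hydroxyl.

**Step 11**
Reactants: 16 8β-hydroxy 6-ketone
Product: 17 6α,8β-diol
Conditions: Me4N[BH(OAc)3], MeCN/AcOH, −30 °C
Reagents that add atoms: none
Why: Evans–Saksena reduction: the axial tertiary 8β-hydroxyl displaces an acetate from boron and the bound hydride is delivered within the complex to the β face of the C6 carbonyl, which gives the equatorial 6α-carbinol, 1,3-anti to the directing group, while free triacetoxyborohydride is too weak to reduce the ketone on its own.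

**Step 12**
Reactants: 17 6α,8β-diol
Product: 18 6α-acetoxy 8β-alcohol (ketal intact)
Conditions: Ac2O, pyridine, 4-(dimethylamino)pyridine (cat.), CH2Cl2, 0 °C to rt
Reagents that add atoms: acetic anhydride, CC(=O)OC(C)=O
Why: Nucleophile-catalysed acylation: the equatorial secondary 6α-hydroxyl is acetylated while the axial tertiary 8β-hydroxyl is too hindered to react under these mild conditions, and being on the opposite face it cannot receive the acetyl group by migration.

**Step 13**
Reactants: 18 6α-acetoxy 8β-alcohol
Product: 19 6α-acetoxy 8β-hydroxy C13 methyl ketone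
Conditions: pyridinium p-toluenesulfonate (cat.), acetone/H2O, 40 °C
Reagents that add atoms: water, O
Why: Mild acid-catalysed ketal hydrolysis: pyridinium p-toluenesulfonate is too weak to ionise the tertiary alcohol or cleave the acetate, and ring closure of the 8β-hydroxyl onto the new C13 ketone is disfavoured because hydroxyl and chain are trans-diaxial in the preferred chair.

**Step 14**
Reactants: 19 6α-acetoxy 8β-hydroxy C13 methyl ketone; 20 allyl diethylphosphonoacetate
Product: 22 allyl (13E)-enoate (allyl ester of the target), via sodium phosphonate 21 (not isolated)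
Conditions: 20, NaH, THF, 0 °C; then 19, 0 °C to rt; chromatography
Reagents that add atoms: none
Why: Horner–Wadsworth–Emmons olefination: the stabilised phosphonate anion adds reversibly to the unhindered methyl ketone and collapses mainly to the E enoate (ester trans to the larger C12 chain), is not basic enough to deprotonate the tertiary alcohol or attack the acetate, and the minor Z isomer is removed by chromatography.

**Step 15**
Reactants: 22 allyl (13E)-enoate
Product: 23 target CNP0221670.1, (2E)-5-[(1S,2S,4S,4aS,8aR)-4-acetoxy-2-hydroxy-2,5,5,8a-tetramethyldecahydronaphthalen-1-yl]-3-methylpent-2-enoic acid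
Conditions: Pd(PPh3)4 (5 mol %), morpholine, THF, rt; then aq KHSO4
Reagents that add atoms: none
Why: Tsuji–Trost-type deallylation: zerovalent palladium ionises only the allyl ester to a π-allyl complex that morpholine intercepts, so the acid is freed under neutral conditions without touching the acetate, the tertiary alcohol or the alkene geometry.

**Compound list**
1 | 2,6-dimethyl-1,4-benzoquinone | CC1=CC(=O)C=C(C)C1=O | starting material
2 | 4-methylpenta-1,3-diene | C=CC=C(C)C | starting material
3 | (4aS,8aR)-2,5,5,8a-tetramethyl-4a,5,8,8a-tetrahydronaphthalene-1,4-dione (cis-fused ene-dione) | O=C1C=C(C)C(=O)[C@]2(C)CC=CC(C)(C)[C@H]12 | intermediate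
4 | 6β-hydroxy enone | O[C@@H]1C=C(C)C(=O)[C@]2(C)CC=CC(C)(C)[C@H]12 | intermediate
5 | 6β-triethylsilyloxy enone | CC[Si](CC)(CC)O[C@@H]1C=C(C)C(=O)[C@]2(C)CC=CC(C)(C)[C@H]12 | intermediate
6 | 2-(2-bromoethyl)-2-methyl-1,3-dioxolane | CC1(CCBr)OCCO1 | starting material
7 | [2-(2-methyl-1,3-dioxolan-2-yl)ethyl]magnesium bromide | CC1(CC[Mg]Br)OCCO1 | intermediate
8 | dichloro[2-(2-methyl-1,3-dioxolan-2-yl)ethyl]cerium | CC1(CC[Ce](Cl)Cl)OCCO1 | intermediate
9 | C9 tertiary allylic alcohol (9β-OH, 9α-chain, 6β-OSiEt3) | CC[Si](CC)(CC)O[C@@H]1C=C(C)[C@@](O)(CCC3(C)OCCO3)[C@]2(C)CC=CC(C)(C)[C@H]12 | intermediate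
10 | triethylammonium salt of the C9 N-(methoxycarbonyl)sulfamate ester | CC[Si](CC)(CC)O[C@@H]1C=C(C)[C@@](OS(=O)(=O)[N-]C(=O)OC)(CCC3(C)OCCO3)[C@]2(C)CC=CC(C)(C)[C@H]12.CC[NH+](CC)CC | intermediate
11 | 6β-triethylsilyloxy 2,7,9(11)-triene (C12 syn to C8) | CC[Si](CC)(CC)O[C@@H]1C=C(C)/C(=C\CC3(C)OCCO3)[C@]2(C)CC=CC(C)(C)[C@H]12 | intermediate
12 | 6β-hydroxy 2,7,9(11)-triene | O[C@@H]1C=C(C)/C(=C\CC3(C)OCCO3)[C@]2(C)CC=CC(C)(C)[C@H]12 | intermediate
13 | 7β,8β-epoxy 6β-alcohol | O[C@@H]1[C@@H]3O[C@]3(C)/C(=C\CC4(C)OCCO4)[C@]2(C)CC=CC(C)(C)[C@H]12 | intermediate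
14 | 6β,8β-diol with exocyclic C9=C11 and C2=C3 | O[C@@H]1C[C@](C)(O)/C(=C\CC3(C)OCCO3)[C@]2(C)CC=CC(C)(C)[C@H]12 | intermediate
15 | saturated 6β,8β-diol (H-9β, chain α) | O[C@@H]1C[C@](C)(O)[C@@H](CCC3(C)OCCO3)[C@]2(C)CCCC(C)(C)[C@H]12 | intermediate
16 | 8β-hydroxy 6-ketone | O=C1C[C@](C)(O)[C@@H](CCC3(C)OCCO3)[C@]2(C)CCCC(C)(C)[C@H]12 | intermediate
17 | 6α,8β-diol | O[C@H]1C[C@](C)(O)[C@@H](CCC3(C)OCCO3)[C@]2(C)CCCC(C)(C)[C@H]12 | intermediate
18 | 6α-acetoxy 8β-alcohol, C13 ethylene ketal | CC(=O)O[C@H]1C[C@](C)(O)[C@@H](CCC3(C)OCCO3)[C@]2(C)CCCC(C)(C)[C@H]12 | intermediate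
19 | 6α-acetoxy 8β-hydroxy C13 methyl ketone | CC(=O)O[C@H]1C[C@](C)(O)[C@@H](CCC(C)=O)[C@]2(C)CCCC(C)(C)[C@H]12 | intermediate
20 | allyl diethylphosphonoacetate | C=CCOC(=O)CP(=O)(OCC)OCC | starting material
21 | sodium salt of allyl diethylphosphonoacetate | C=CCOC(=O)[CH-]P(=O)(OCC)OCC.[Na+] | intermediate
22 | allyl ester of the target (13E) | CC(=O)O[C@H]1C[C@](C)(O)[C@@H](CC/C(C)=C/C(=O)OCC=C)[C@]2(C)CCCC(C)(C)[C@H]12 | intermediate
23 | CNP0221670.1 | CC(=O)O[C@H]1C[C@](C)(O)[C@@H](CC/C(C)=C/C(=O)O)[C@]2(C)CCCC(C)(C)[C@H]12 | target

**Total steps:** 15. **Longest linear sequence:** 15 steps (1 to 23).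

**Steps most likely to fail**

**Step 1.**
- What may go wrong: the cycloaddition may stall because the Z-methyl of the diene raises the energy of the s-cis conformer. The strongly acidic catalyst may instead start cationic oligomerisation of the diene. Warming to force conversion would erode face selectivity.
- Fallback (sets out from 1 and 2, returns at 4): catalytic enantiocontrol is given up and the single enantiomer is obtained by resolution.
- 1 and 2 are pressed together at 12–15 kbar in CH2Cl2 with Eu(fod)3 (fod = 6,6,7,7,8,8,8-heptafluoro-2,2-dimethyl-3,5-octanedionate). This mild oxophilic Lewis acid binds the same unhindered carbonyl, and the steric veto on joining two fully substituted carbons acts in the same direction.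
- This should give 3 together with its mirror image ent-3 F1.
- Luche reduction as in step 2 gives 4 together with ent-4 F2.
- Esterification with (S)-2-methoxy-2-phenylacetic acid (N,N'-dicyclohexylcarbodiimide, 4-(dimethylamino)pyridine) gives the O-methylmandelate of 4 F3 and the O-methylmandelate of ent-4 F4. These are diastereomers and are separated by chromatography or crystallisation.
- K2CO3 in MeOH releases 4 from F3.

**Step 9.**
- What may go wrong: the iridium catalyst must reach a trisubstituted alkene wedged between two fully substituted carbons from the concave β face. Failure would show as lack of turnover, as hydrogen delivery from the open α face, or as acid-induced ionisation of the tertiary allylic alcohol.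
- Fallback (sets out from 9, returns at 15, and also bypasses steps 5 to 8): H-9 is delivered by a sigmatropic shift instead of a catalyst.
- Babler–Dauben oxidative transposition of 9 (pyridinium chlorochromate, NaOAc, CH2Cl2) gives the 6β-silyloxy 8-en-7-one F5.
- Condensation with p-toluenesulfonyl hydrazide gives the tosylhydrazone F6.
- Catecholborane adds hydride to C7 from the convex α face. On warming with NaOAc·3H2O the resulting 7β-diazene loses nitrogen in a retro-ene reaction that places hydrogen on the β face of C9 and moves the alkene to C7=C8. This gives the 6β-silyloxy 7-ene F7.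
- Bu4NF frees the allylic alcohol F8.
- VO(acac)2/t-BuOOH gives the 7β,8β-epoxy alcohol F9.
- LiAlH4 opens it at C7 to the 2-ene 6β,8β-diol F10.
- H2 over Pd on carbon saturates C2=C3 to give 15.

**Step 11 (together with the handling of 16).**
- What may go wrong: enolisation at C5 in the acidic medium would convert the cis fusion into the more stable trans fusion. A sluggish exchange of the hindered tertiary hydroxyl on boron would allow undirected α-face reduction back to the 6β-carbinol.
- Fallback (sets out from 16, returns at 17): hydride delivery is replaced by single-electron reduction with SmI2 in THF/MeOH at 0 °C.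
- The samarium ketyl, chelated by the 8β-hydroxyl, is protonated to the more stable equatorial 6α-alkoxide. This is the known anti-selective reduction of β-hydroxy ketones, and it is fast under nearly neutral conditions.
- This detour makes no compound outside the list (F0).

**Further compounds**
F1 | step 1 | ent-3, (4aR,8aS)-2,5,5,8a-tetramethyl-4a,5,8,8a-tetrahydronaphthalene-1,4-dione | O=C1C=C(C)C(=O)[C@@]2(C)CC=CC(C)(C)[C@@H]12
F2 | step 1 | ent-4 | O[C@H]1C=C(C)C(=O)[C@@]2(C)CC=CC(C)(C)[C@@H]12
F3 | step 1 | (S)-O-methylmandelate of 4 | CO[C@H](C(=O)O[C@@H]1C=C(C)C(=O)[C@]2(C)CC=CC(C)(C)[C@H]12)c1ccccc1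
F4 | step 1 | (S)-O-methylmandelate of ent-4 | CO[C@H](C(=O)O[C@H]1C=C(C)C(=O)[C@@]2(C)CC=CC(C)(C)[C@@H]12)c1ccccc1
F5 | step 9 | 6β-triethylsilyloxy 8-en-7-one | CC[Si](CC)(CC)O[C@@H]1C(=O)C(C)=C(CCC3(C)OCCO3)[C@]2(C)CC=CC(C)(C)[C@H]12
F6 | step 9 | C7 tosylhydrazone of F5 | CC[Si](CC)(CC)O[C@@H]1C(=NNS(=O)(=O)c4ccc(C)cc4)C(C)=C(CCC3(C)OCCO3)[C@]2(C)CC=CC(C)(C)[C@H]12
F7 | step 9 | 6β-triethylsilyloxy 2,7-diene with H-9β | CC[Si](CC)(CC)O[C@@H]1C=C(C)[C@@H](CCC3(C)OCCO3)[C@]2(C)CC=CC(C)(C)[C@H]12
F8 | step 9 | 6β-hydroxy 2,7-diene with H-9β | O[C@@H]1C=C(C)[C@@H](CCC3(C)OCCO3)[C@]2(C)CC=CC(C)(C)[C@H]12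
F9 | step 9 | 7β,8β-epoxy 6β-alcohol with H-9β | O[C@@H]1[C@@H]3O[C@]3(C)[C@@H](CCC4(C)OCCO4)[C@]2(C)CC=CC(C)(C)[C@H]12
F10 | step 9 | 2-ene 6β,8β-diol with H-9β | O[C@@H]1C[C@](C)(O)[C@@H](CCC3(C)OCCO3)[C@]2(C)CC=CC(C)(C)[C@H]12
F0 | step 11 | none | none
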